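**Assumptions**
- The target SMILES has no stereocenters (isoirigenin is achiral), so there is no enantiomer to set. The only transient stereocenter, in compound 9, is racemic and is destroyed in the next step.
- Simple reagents (BnBr, MeI, H₂O₂ and so on) are described in each step but not numbered.

**Retrosynthesis**
1. Isoirigenin (11) comes from global hydrogenolysis of the tri-O-benzyl isoflavone 10. The 5-, 7- and 5'-OH groups are masked as benzyl ethers, and the 8-, 3'- and 4'-OMe groups are installed early.
2. The pyranone ring (C2 and O1) is closed last but one. An acid cyclization of the 2'-hydroxyaryl 1,2-diaryl-3,3-dimethoxypropanone 9 does this.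
3. Key bold step: hypervalent-iodine oxidative 1,2-aryl migration of 2'-hydroxychalcone 8. This moves the B ring from Cβ to Cα, so the isoflavone skeleton forms with no cross-coupling and no deoxybenzoin formylation.
4. Chalcone 8 comes from a Claisen–Schmidt condensation of acetophenone 5 and aldehyde 7. Ketone 5 is built from phloroacetophenone by dibenzylation, ortho-formylation, Dakin oxidation and selective O-methylation, which installs the 8-OMe. Aldehyde 7 comes from commercial 5-hydroxyveratraldehyde.
5. Ring order: A and B rings are commercial, then the enone linker (chalcone), then the aryl shift, then the C ring.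

**Route**

**Step 1**
Reactants: 1 (2,4,6-trihydroxyacetophenone, phloroacetophenone)
Product: 2 (1-[4,6-bis(benzyloxy)-2-hydroxyphenyl]ethanone)
Conditions: BnBr (2.1 equiv), K₂CO₃, acetone, reflux, 12 h
Reagents that add atoms: benzyl bromide, BrCc1ccccc1
Why: Williamson O-benzylation; the 2-OH stays free because it is chelated to the C=O, and the two symmetry-equivalent OH groups (4 and 6) are alkylated. No stereocenter.

**Step 2**
Reactants: 2
Product: 3 (1-[3-formyl-4,6-bis(benzyloxy)-2-hydroxyphenyl]ethanone)
Conditions: MgCl₂, Et₃N, (CH₂O)ₙ, MeCN, reflux, 6 h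
Reagents that add atoms: paraformaldehyde (formaldehyde), C=O
Why: Mg-phenoxide-directed ortho-formylation (Casnati–Skattebøl) puts CHO at C3', ortho to the free OH, rather than at C5' between the two OBn groups. No stereocenter.

**Step 3**
Reactants: 3
Product: 4 (1-[4,6-bis(benzyloxy)-2,3-dihydroxyphenyl]ethanone)
Conditions: 30% H₂O₂, 1 M NaOH, MeOH, 0 °C to rt, 2 h, then mild acid workup
Reagents that add atoms: hydrogen peroxide, OO
Why: Dakin oxidation of an o-hydroxybenzaldehyde. Aryl migration to oxygen gives the aryl formate, which is hydrolysed to the catechol. No stereocenter.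

**Step 4**
Reactants: 4
Product: 5 (1-[4,6-bis(benzyloxy)-2-hydroxy-3-methoxyphenyl]ethanone)
Conditions: MeI (1.05 equiv), K₂CO₃, acetone, rt, 6 h
Reagents that add atoms: methyl iodide, CI
Why: Chemoselective O-methylation (Williamson). The free 3-OH is more nucleophilic than the 2-OH chelated to the ketone, which gives the 8-OMe pattern. No stereocenter.

**Step 5**
Reactants: 6 (3-hydroxy-4,5-dimethoxybenzaldehyde, 5-hydroxyveratraldehyde)
Product: 7 (3-benzyloxy-4,5-dimethoxybenzaldehyde)
Conditions: BnBr, K₂CO₃, DMF, rt, 8 h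
Reagents that add atoms: benzyl bromide, BrCc1ccccc1
Why: Williamson O-benzylation of a phenol. No stereocenter.

**Step 6**
Reactants: 5 and 7
Product: 8 ((E)-1-[4,6-bis(benzyloxy)-2-hydroxy-3-methoxyphenyl]-3-[3-(benzyloxy)-4,5-dimethoxyphenyl]prop-2-en-1-one)
Conditions: 50% aq. KOH (excess), EtOH, rt, 48–72 h
Reagents that add atoms: none
Why: Claisen–Schmidt (aldol) condensation; excess base is needed because the phenol consumes one equivalent, and the thermodynamic E-enone forms.

**Step 7 (key step)**
Reactants: 8
Product: 9 (1-[4,6-bis(benzyloxy)-2-hydroxy-3-methoxyphenyl]-2-[3-(benzyloxy)-4,5-dimethoxyphenyl]-3,3-dimethoxypropan-1-one, racemic)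
Conditions: PhI(OAc)₂ (1.5 equiv), H₂SO₄, HC(OMe)₃, MeOH, 0 °C to rt, 12 h
Reagents that add atoms: methanol, CO (trimethyl orthoformate, COC(OC)OC, serves as co-solvent and dehydrating agent)
Why: Oxidative 1,2-aryl migration of a chalcone. I(III) and MeOH add across the enone alkene with OMe at the benzylic Cβ and I at Cα. The electron-rich 3,4,5-trioxygenated aryl then shifts to Cα with loss of PhI, and the resulting oxocarbenium is trapped as the dimethyl acetal. The new benzylic stereocenter is racemic and is destroyed in Step 8.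

**Step 8**
Reactants: 9
Product: 10 (5,7,5'-tri-O-benzyl-isoirigenin: 5,7-bis(benzyloxy)-3-[3-(benzyloxy)-4,5-dimethoxyphenyl]-8-methoxy-4H-chromen-4-one)
Conditions: TsOH·H₂O (0.2 equiv), toluene, 80 °C, 3 h
Reagents that add atoms: none
Why: Acid-mediated acetal ionization, intramolecular attack by the 2'-OH on the oxocarbenium, and loss of MeOH (two MeOH lost in all) give the chromone C2=C3 bond (oxa-cyclodehydration). The achiral aromatic chromone is formed, so the stereocenter is removed.

**Step 9**
Reactants: 10
Product: 11 (isoirigenin)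
Conditions: H₂ (1 atm), 10% Pd/C, THF–MeOH, rt, monitored by TLC (about 4 h)
Reagents that add atoms: none (H₂ adds only hydrogen)
Why: Catalytic hydrogenolysis removes all three aryl benzyl ethers (5-, 7-, 5'-O-Bn). The aryl OMe groups and the chromone C=O and C2=C3 survive at 1 atm.

**Self-check**
- Target ring and substituents: the target is a 5,7-dihydroxy-8-methoxychromone with a 3-aryl group (3'-OMe, 4'-OMe, 5'-OH). A ring: 2'-OH becomes O1, 6'-OBn becomes 5-OH, 4'-OBn becomes 7-OH, 3'-OMe becomes 8-OMe. B ring: the 3-OBn-4,5-diOMe pattern of 7 becomes 5'-OH, 4'-OMe, 3'-OMe.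
- Atom balance (formulas): 1 C₈H₈O₄; 2 C₂₂H₂₀O₄; 3 C₂₃H₂₀O₅; 4 C₂₂H₂₀O₅; 5 C₂₃H₂₂O₅; 6 C₉H₁₀O₄; 7 C₁₆H₁₆O₄; 8 C₃₉H₃₆O₈; 9 C₄₁H₄₂O₁₀; 10 C₃₉H₃₄O₈; 11 C₁₈H₁₆O₈. This matches the target formula.
- Group survival: benzyl ethers tolerate base, the I(III)/acid conditions and TsOH; methyl ethers tolerate everything including hydrogenolysis.
- Stereochemistry: the target has none, and the transient center in 9 is removed in Step 8.

**Compound list**
1 | 2,4,6-trihydroxyacetophenone | CC(=O)c1c(O)cc(O)cc1O | starting material
2 | 1-[4,6-bis(benzyloxy)-2-hydroxyphenyl]ethanone | CC(=O)c1c(O)cc(OCc2ccccc2)cc1OCc1ccccc1 | intermediate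
3 | 3-formyl-4,6-bis(benzyloxy)-2-hydroxyacetophenone | CC(=O)c1c(O)c(C=O)c(OCc2ccccc2)cc1OCc1ccccc1 | intermediate
4 | 4,6-bis(benzyloxy)-2,3-dihydroxyacetophenone | CC(=O)c1c(O)c(O)c(OCc2ccccc2)cc1OCc1ccccc1 | intermediate
5 | 4,6-bis(benzyloxy)-2-hydroxy-3-methoxyacetophenone | CC(=O)c1c(O)c(OC)c(OCc2ccccc2)cc1OCc1ccccc1 | intermediate
6 | 3-hydroxy-4,5-dimethoxybenzaldehyde | COc1cc(C=O)cc(O)c1OC | starting material
7 | 3-benzyloxy-4,5-dimethoxybenzaldehyde | COc1cc(C=O)cc(OCc2ccccc2)c1OC | intermediate
8 | (E)-chalcone from 5 and 7 | COc1cc(/C=C/C(=O)c2c(O)c(OC)c(OCc3ccccc3)cc2OCc2ccccc2)cc(OCc2ccccc2)c1OC | intermediate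
9 | 1,2-diaryl-3,3-dimethoxypropan-1-one (racemic) | COc1cc(C(C(OC)OC)C(=O)c2c(O)c(OC)c(OCc3ccccc3)cc2OCc2ccccc2)cc(OCc2ccccc2)c1OC | intermediate
10 | 5,7,5'-tri-O-benzyl-isoirigenin | COc1cc(-c2coc3c(OC)c(OCc4ccccc4)cc(OCc4ccccc4)c3c2=O)cc(OCc2ccccc2)c1OC | intermediate
11 | isoirigenin | COc1cc(-c2coc3c(OC)c(O)cc(O)c3c2=O)cc(O)c1OC | target

**Totals**
- Total steps: 9.
- Longest linear sequence: 8 steps (1 → 2 → 3 → 4 → 5 → 8 → 9 → 10 → 11); the benzylation of 6 to 7 runs in parallel.

**Three steps most likely to fail**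
1. **Step 7 (oxidative aryl migration).** The very electron-rich A and B rings may be over-oxidised, and flavanone or aurone byproducts can form. Fallback: drop the aryl shift and build the C3–aryl bond by cross-coupling. Convert 5 to its DMF-DMA enaminone, iodinate with I₂ to the 3-iodochromone, then run a Suzuki coupling with the 3-benzyloxy-4,5-dimethoxyphenylboronic acid.
2. **Step 2 (C3'-formylation).** The acyl-chelated phenol is sluggish, and C5' is a competing site. Fallback: replace formylation and Dakin with NIS iodination of 2 at C3' followed by Cu(I)-catalysed methoxylation with NaOMe, which installs the 3'-OMe directly.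
3. **Step 9 (hydrogenolysis).** Pd/C may also reduce the chromone C2=C3 bond. Fallback: Lewis-acid debenzylation with BCl₃ and pentamethylbenzene in CH₂Cl₂ at –78 °C, a non-reductive cleavage that leaves the methyl ethers and the enone untouched.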